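**Assumptions.** Pterocarpan numbering is used throughout (O5, C6, C6a, C6b, C7–C10, C10a, O11, C11a, C11b, C1–C4, C4a). The target SMILES decodes to the cis-(6aR,11aR) pterocarpan with a 2,2-dimethylpyran on C2/C3 (O on C3), a second one on C7/C8 (O on C8), 9-OH and 10-prenyl. The route is written for the enantiomer of the TADDOL titanium complex that gives the (6aR,11aR) series; I cannot assign the facial sense from first principles, so the choice is fixed by the first run, both hands of the ligand being equally commercial.

## Retrosynthetic overview

1. The usual isoflavone → isoflavanone reduction/cyclisation is avoided. Instead, the dihydrofuran C ring (C6a–C6b and C11a–O11 bonds) and both stereocentres come from one enantioselective Ti-TADDOLate quinone–chromene formal [3+2] between bis-chromene 7 and 2-allyloxy-1,4-benzoquinone 9.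
2. That cycloaddition delivers the D ring as an arene with 8-OH and 9-O-allyl. The allyl group is never removed: it is relayed to C10 by aromatic Claisen rearrangement (freeing 9-OH) and converted to prenyl by cross-metathesis.
3. The D-ring pyran is built on the 8-OH by 1,1-dimethylpropargyl ether Claisen/6π closure at C7, in the same thermal operation as the allyl shift.
4. Bis-chromene 7 comes from resorcinol: chromanone → chromenol → ortho-formylation → Schweizer chromene annulation. No protecting groups are used.
5. Ring order: A (resorcinol) → A-ring dimethylpyran → B (2H-pyran) → C (dihydrofuran, with D arene from the quinone) → D-ring dimethylpyran.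

## Route

**Step 1**
Reactants: 1 resorcinol; 2 3-methylbut-2-enoic acid
Product: 3 7-hydroxy-2,2-dimethylchroman-4-one
Conditions: MeSO3H, P2O5, 70 °C
Reagents that add atoms: none (both partners are numbered reactants)
Why: Friedel–Crafts acylation at C4 of resorcinol followed by intramolecular oxa-Michael addition of the ortho OH onto the β,β-dimethyl enone closes the chromanone regiospecifically.

**Step 2**
Reactants: 3
Product: 4 (±)-2,2-dimethylchromane-4,7-diol
Conditions: NaBH4 (excess), MeOH–THF, 0 °C → rt
Reagents that add atoms: none
Why: Borohydride reduction of the aryl ketone; the new carbinol centre is racemic and is destroyed in the next step.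

**Step 3**
Reactants: 4
Product: 5 2,2-dimethyl-2H-chromen-7-ol
Conditions: p-TsOH·H2O (cat.), PhMe, 80 °C
Reagents that add atoms: none
Why: Acid-catalysed E1 dehydration of a p-hydroxybenzylic alcohol, which can only eliminate toward C3 to give the conjugated chromene.

**Step 4**
Reactants: 5
Product: 6 7-hydroxy-2,2-dimethyl-2H-chromene-6-carbaldehyde
Conditions: MgCl2, Et3N, (CH2O)n, MeCN, reflux
Reagents that add atoms: paraformaldehyde (formaldehyde unit), C=O
Why: Casnati–Skattebøl magnesium-phenoxide ortho-formylation, which should favour C6 (para to the ring oxygen, unhindered) over C8 (flanked by two oxygens), as with 3-alkoxyphenols.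

**Step 5**
Reactants: 6
Product: 7 2,2-dimethyl-2H,8H-pyrano[3,2-g]chromene (linear bis-chromene; xanthyletin with CH2 in place of the lactone C=O)
Conditions: NaH, DMF, 0 °C; then CH2=CHPPh3Br, 25 → 80 °C
Reagents that add atoms: vinyltriphenylphosphonium bromide, C=C[P+](c1ccccc1)(c1ccccc1)c1ccccc1.[Br-] (supplies the O–CH2–CH= unit)
Why: Schweizer chromene synthesis: the phenoxide adds to the vinylphosphonium salt and the resulting ylide undergoes intramolecular Wittig olefination with the ortho aldehyde, giving the ring (cis) alkene.

**Step 6**
Reactants: 8 2-(allyloxy)phenol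
Product: 9 2-(allyloxy)-1,4-benzoquinone
Conditions: (KSO3)2NO, KH2PO4, H2O–acetone, 0 °C → rt; use cold and fresh
Reagents that add atoms: Fremy's salt, [K+].[K+].[O]N(S(=O)(=O)[O-])S(=O)(=O)[O-] (supplies the para oxygen)
Why: Teuber oxidation of a phenol with a free para position gives the p-quinone (as guaiacol gives 2-methoxybenzoquinone), and the allyl ether is inert.

**Step 7 (key step)**
Reactants: 7 bis-chromene (1.0 equiv); 9 quinone (1.2 equiv)
Product: 10 (6aR,11aR)-9-(allyloxy)-8-hydroxy-pterocarpan carrying the 2,2-dimethyl-2H-pyran fused at C2/C3 (O on C3)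
Conditions: TADDOL–TiCl2 complex (from TiCl4/Ti(OiPr)4 1:1 + TADDOL, 2–3 equiv, enantiomer chosen for 6aR,11aR), CH2Cl2–PhMe, −78 °C; then warm to −20 °C (cat. TFA if cyclobutane persists)
Reagents that add atoms: none
Why: Engler-type Lewis-acid-promoted quinone–styrene formal [3+2] cycloaddition: Ti(IV) chelated between C1=O and the 2-allyloxy oxygen activates quinone C5, the styrenic C3 of the unhindered 2H-chromene alkene of 7 (the other alkene is neopentyl-shielded by the gem-dimethyl group) adds there, the p-alkoxybenzylic cation is trapped by the C4 oxygen and the ring aromatises (any kinetic [2+2] cyclobutane funnels to the same product on warming). The C2-symmetric TADDOLate selects the chromene face in the C–C bond-forming event to set C6a (R), and C11a (R) follows because only cis 6/5 ring closure is possible.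

**Step 8**
Reactants: 10
Product: 11 the 8-O-(2-methylbut-3-yn-2-yl) ether of 10, (6aR,11aR)
Conditions: 3-chloro-3-methylbut-1-yne, DBU, CuCl2·2H2O (cat.), MeCN, 0 °C → rt
Reagents that add atoms: 3-chloro-3-methylbut-1-yne, CC(C)(Cl)C#C
Why: Copper-catalysed O-propargylation of the only free phenol with a tertiary propargylic chloride (via a copper acetylide/allenylidene); the stereocentres are untouched.

**Step 9**
Reactants: 11
Product: 12 (6aR,11aR)-10-allyl-9-hydroxy-pterocarpan with 2,2-dimethyl-2H-pyrans fused at C2/C3 (O on C3) and at C7/C8 (O on C8)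
Conditions: PhNEt2, 140 °C then 195 °C, sealed tube
Reagents that add atoms: none
Why: Two regiochemically forced sigmatropic cascades run in one pot: propargyl Claisen to C7 (the only free ortho site of O8), then 1,5-H shift and oxa-6π closure to the chromene; and aromatic allyl Claisen from O9 to C10 (its only free ortho site; the para position is blocked), which unveils the 9-OH. Neutral/basic thermal conditions cannot epimerise C6a, and C11a can only re-close cis.

**Step 10**
Reactants: 12
Product: 13 Lespecyrtin E4
Conditions: Grubbs II (5 mol%), 2-methylbut-2-ene/CH2Cl2, 40 °C, sealed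
Reagents that add atoms: 2-methylbut-2-ene, CC=C(C)C (supplies the =C(CH3)2 terminus)
Why: Olefin cross-metathesis of a terminal allylarene with excess 2-methyl-2-butene gives the prenyl group; the free phenol is tolerated and the two cyclic, quaternary-flanked chromene alkenes are metathesis spectators.

## Compound list

1 | resorcinol | Oc1cccc(O)c1 | starting material
2 | 3-methylbut-2-enoic acid | CC(C)=CC(=O)O | starting material
3 | 7-hydroxy-2,2-dimethylchroman-4-one | CC1(C)CC(=O)c2ccc(O)cc2O1 | intermediate
4 | (±)-2,2-dimethylchromane-4,7-diol | CC1(C)CC(O)c2ccc(O)cc2O1 | intermediate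
5 | 2,2-dimethyl-2H-chromen-7-ol | CC1(C)C=Cc2ccc(O)cc2O1 | intermediate
6 | 7-hydroxy-2,2-dimethyl-2H-chromene-6-carbaldehyde | CC1(C)C=Cc2cc(C=O)c(O)cc2O1 | intermediate
7 | 2,2-dimethyl-2H,8H-pyrano[3,2-g]chromene | CC1(C)C=Cc2cc3C=CCOc3cc2O1 | intermediate
8 | 2-(allyloxy)phenol | C=CCOc1ccccc1O | starting material
9 | 2-(allyloxy)-1,4-benzoquinone | C=CCOC1=CC(=O)C=CC1=O | intermediate
10 | (6aR,11aR)-9-(allyloxy)-8-hydroxy-2,3-(2,2-dimethylpyrano)pterocarpan | c1c(OCC=C)c(O)cc3c1O[C@H]1c4cc5c(cc4OC[C@@H]31)OC(C)(C)C=C5 | intermediate
11 | 8-O-(2-methylbut-3-yn-2-yl) ether of 10 | c1c(OCC=C)c(OC(C)(C)C#C)cc3c1O[C@H]1c4cc5c(cc4OC[C@@H]31)OC(C)(C)C=C5 | intermediate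
12 | (6aR,11aR)-10-allyl-9-hydroxy-bis(2,2-dimethylpyrano)[2,3:7,8]pterocarpan | C=CCc1c(O)c2c(c3c1O[C@H]1c4cc5c(cc4OC[C@@H]31)OC(C)(C)C=C5)C=CC(C)(C)O2 | intermediate
13 | Lespecyrtin E4 | CC(C)=CCc1c(O)c2c(c3c1O[C@H]1c4cc5c(cc4OC[C@@H]31)OC(C)(C)C=C5)C=CC(C)(C)O2 | target

## Summary

**Total steps:** 10.
**Longest linear sequence:** 9 (steps 1–5, then 7–10 from resorcinol); step 6 is a one-step branch.

**Three steps most likely to fail**

1. **Step 7 (asymmetric quinone–chromene [3+2]).** Risks: competing attack at the dimethylchromene alkene of 7 and moderate ee. Fallback: abandon the cycloaddition and make the same pterocarpan phenol by the isoflavone route. That means Suzuki coupling of the 3-iodo-pyranochromone with a 2,4,5-trioxygenated arylboronate, Ru-TsDPEN transfer hydrogenation of the 2'-hydroxyisoflavanone with dynamic kinetic resolution, and acid-mediated ring closure.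
2. **Step 9 (tandem double Claisen at 195 °C).** Risks: incomplete allyl shift or thermal decomposition of the bis-chromene. Fallback: separate the two events and change how the prenyl arrives. Form the D-ring pyran at ≤140 °C, remove the O-allyl with Pd(0), O-alkylate the 9-OH with 3-chloro-3-methylbutyne, semi-hydrogenate (Lindlar) to the 1,1-dimethylallyl ether, and run a ~110 °C Claisen that delivers the C10 prenyl directly, so step 10 is not needed.
3. **Step 5 (Schweizer annulation on an electron-rich, deactivated salicylaldehyde).** Risk: low conversion in the intramolecular Wittig step. Fallback: build the 2H-pyran by ring-closing metathesis instead: O-allylate 6, methylenate the aldehyde (Ph3P=CH2) to the styrene, and close with Grubbs II.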